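With the rate constants hidden, reckon from the charges and the earlier runs.

| setting | summer | winter | autumn | flask |
|---|---|---|---|---|
| starting material | 0.10 M | 0.10 M | 0.10 M | 0.10 M |
| second substrate | 0.050 M | 0.050 M | 0.10 M | 0.0500 M |
| enzyme | 92 µM | 150 µM | 66 µM | 66 µM |
| impurity | 9.5 µM | 9.5 µM | 9.5 µM | 9.5 µM |
| remark | run made earlier | run made earlier | run made earlier |  |

- summer (time / d: target / %, starting material / %): 1.67: 49, 5; 3.00: 60, 2; 5.00: 61, 1; 6.00: 62, 1; 8.00: 59, 0; 10.0: 63, 1
- winter (time / d: target / %, starting material / %): 0.625: 51, 21; 1.67: 73, 1; 3.00: 74, 2; 5.00: 73, 0; 8.00: 70, 0; 10.0: 75, 4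
- autumn (time / d: target / %, starting material / %): 2.08: 37, 7; 4.00: 47, 0; 6.00: 46, 0; 8.00: 50, 1; 10.0: 47, 0

(readings scatter by 2 percentage points)

- in percentages every species weighs as the starting material in it: one homo dimer counts as two
- the analysis behind the earlier runs scatters by 2 percentage points, standard deviation
- what may be going on: starting material + enzyme <-> complex A; complex A -> enzyme + target; second substrate + enzyme <-> complex B; complex B -> enzyme + second product; 2 starting material -> homo dimer; enzyme + impurity -> spent catalyst

1. apparent order in enzyme when 20 % of the starting material are converted (percent change of the rate of making target for one percent more enzyme charged)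

Face the apparent clash first. The flask charges 9.5 µM of impurity against 0.10 M of starting material, a ratio of 10500, yet a catalyst poison at this level may lift the order in enzyme above one. Clear it by holding the impurity against the enzyme instead: the proposed poisoning step removes one enzyme per impurity, and the impurity is the limiting reagent of that step.

Define the active fraction f, the share of charged enzyme left working after complete titration: 0.856. Enzyme is far below the second substrate, so at fixed composition the substrates set how working enzyme divides among its forms, and the rate of making target scales with charged enzyme minus impurity. Differentiate the logarithm of that rate: the order is the inverse of f, 1.17.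

The forecast gives 1.13, below this reckoning of 1.17, with the reservation “If poisoning is incomplete at this early point (a few hours), the order approaches 1”.

The flask gives 1.2, and the forecast stands within the tolerance.

    starting material + enzyme ⇌ complex A (K = 4.00 M⁻¹, k = 27.0 M⁻¹ s⁻¹)
    complex A → enzyme + target (k = 0.0520 s⁻¹)
    second substrate + enzyme ⇌ complex B (K = 13.0 M⁻¹, k = 34.0 M⁻¹ s⁻¹)
    complex B → enzyme + second product (k = 0.0310 s⁻¹)
    2 starting material → homo dimer (k = 8.00 × 10⁻⁵ M⁻¹ s⁻¹)
    enzyme + impurity → spent catalyst (k = 260 M⁻¹ s⁻¹)

Take the flask at 1.20 d: impurity stands at 0 % of its own charge and spent catalyst at 14.4 % of the catalyst charged, the share outside f being 14.4 %. With enzyme as charged, the impurity lifetime is 0.971 min, far shorter than the 0.127 d taken to reach 20 % conversion. Put f to the summer run: 0.897, which gives a reckoned order of 1.12.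

All runs come from a simulation for substances that don't exist; noise was put on by code.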